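**Retrosynthetic overview**
- The isoflavone is taken back to the flavanone with the same skeleton. The last step is an oxidative 2,3-aryl shift: ring C is kept and the aryl group moves from C2 to C3. Before it, the single phenol is O-methylated.
- The flavanone is taken back to 2,4-dihydroxybenzaldehyde, prenal and paeonol, joined in one flask by a three-component double annulation.
- Ring order: rings A and B are bought. Ring D (2,2-dimethyl-2H-pyran) closes first, at the carbon between the two oxygens of the aldehyde. Ring C closes second in the same operation, as a chromanone, and becomes the 4-pyranone in the final aryl shift.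

Assumption: the target has no stereocentre, so it is made as the one achiral compound; the two flavanone intermediates are racemic and their C2 centre is destroyed in the last step.

**Step 1**
Reactants: 1 2,4-dihydroxybenzaldehyde; 2 3-methylbut-2-enal (prenal); 3 1-(2-hydroxy-4-methoxyphenyl)ethan-1-one (paeonol)
Product: 6 (±)-2-(5-hydroxy-2,2-dimethyl-2H-chromen-6-yl)-7-methoxychroman-4-one, via chromene aldehyde 4 (not isolated), via hydroxychalcone 5 (not isolated)
Conditions: 2 (1.1 equiv), ethylenediammonium diacetate (10 mol%), o-xylene, 140 °C, 6 h; then 3 (1.0 equiv), pyrrolidine (0.5 equiv), 100 °C, 16 h, same flask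
Reagents that add atoms: none
Why: Ethylenediammonium diacetate turns prenal into an iminium that condenses at C3 of 1 (the carbon between the two oxygens, because the 2-hydroxyl is held in a hydrogen bond to the aldehyde) and the dienone closes ring D by oxa-6π electrocyclisation (formal [3+3] chromene annulation), after which pyrrolidine mediates a Kabbe-type aldol condensation of aldehyde 4 with 3 and 6-endo oxa-Michael addition of hydroxychalcone 5 closes ring C, the new C2 stereocentre forming without control as a racemate that is erased in step 3.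

**Step 2**
Reactants: 6 (±)-2-(5-hydroxy-2,2-dimethyl-2H-chromen-6-yl)-7-methoxychroman-4-one
Product: 7 (±)-7-methoxy-2-(5-methoxy-2,2-dimethyl-2H-chromen-6-yl)chroman-4-one
Conditions: MeI (1.5 equiv), K2CO3, acetone, 56 °C
Reagents that add atoms: iodomethane (MeI), CI
Why: Williamson O-methylation of the only free phenol; no stereocentre is formed and C2 stays racemic.

**Step 3**
Reactants: 7 (±)-7-methoxy-2-(5-methoxy-2,2-dimethyl-2H-chromen-6-yl)chroman-4-one
Product: 8 7-methoxy-3-(5-methoxy-2,2-dimethyl-2H-chromen-6-yl)-4H-chromen-4-one (target, achiral)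
Conditions: PhI(OH)OTs (1.2 equiv), HC(OMe)3, H2SO4 (cat.), rt
Reagents that add atoms: none
Why: Hypervalent-iodine oxidative rearrangement of a flavanone to an isoflavone (2,3-aryl migration): the enol ether formed in HC(OMe)3/acid is attacked at C3 by the iodane, the very electron-rich 2-methoxy-4-alkoxyaryl group shifts from C2 to C3 as PhI leaves, and proton loss from the oxocarbenium gives the C2=C3 double bond, which removes the only stereocentre.

**Compound list**
1 | 2,4-dihydroxybenzaldehyde | O=Cc1ccc(O)cc1O | starting material
2 | 3-methylbut-2-enal (prenal) | CC(C)=CC=O | starting material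
3 | 1-(2-hydroxy-4-methoxyphenyl)ethan-1-one (paeonol) | CC(=O)c1ccc(OC)cc1O | starting material
4 | 5-hydroxy-2,2-dimethyl-2H-chromene-6-carbaldehyde (not isolated) | O=Cc1ccc2OC(C)(C)C=Cc2c1O | intermediate
5 | (E)-1-(2-hydroxy-4-methoxyphenyl)-3-(5-hydroxy-2,2-dimethyl-2H-chromen-6-yl)prop-2-en-1-one (not isolated) | COc1ccc(C(=O)/C=C/c2ccc3OC(C)(C)C=Cc3c2O)c(O)c1 | intermediate
6 | (±)-2-(5-hydroxy-2,2-dimethyl-2H-chromen-6-yl)-7-methoxychroman-4-one, racemic at C2 | COc1ccc2C(=O)CC(c3ccc4OC(C)(C)C=Cc4c3O)Oc2c1 | intermediate
7 | (±)-7-methoxy-2-(5-methoxy-2,2-dimethyl-2H-chromen-6-yl)chroman-4-one, racemic at C2 | COc1ccc2C(=O)CC(c3ccc4OC(C)(C)C=Cc4c3OC)Oc2c1 | intermediate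
8 | 7-methoxy-3-(5-methoxy-2,2-dimethyl-2H-chromen-6-yl)-4H-chromen-4-one, achiral | COc1ccc2c(=O)c(-c3ccc4c(c3OC)C=CC(C)(C)O4)coc2c1 | target

**Total step count:** 3
**Longest linear sequence:** 3 steps (three starting materials converge in step 1)

**Steps most likely to fail**

Step 1 is the riskiest. Prenal left over after the first stage can be captured by paeonol and pyrrolidine. The free-phenol, electron-rich aldehyde 4 is a slow aldol acceptor. The hydroxychalcone/flavanone equilibrium may stop before ring C closes. The fallback sets out from 1 and comes back at 6, and builds ring D with no enal in the flask. 1 is alkylated at the free 4-hydroxyl with 3-chloro-3-methylbut-1-yne (K2CO3, KI, CuI cat., acetone, 56 °C) to 2-hydroxy-4-[(2-methylbut-3-yn-2-yl)oxy]benzaldehyde F1. Heating F1 alone in o-xylene at 140 °C gives 4 by aromatic propargyl Claisen rearrangement, 1,5-hydrogen shift and oxa-6π closure, again directed to the carbon between the oxygens by the hydrogen-bonded hydroxy aldehyde. Isolated 4 is condensed with 3 under KOH in EtOH (Claisen–Schmidt) to isolated 5, and 5 is cyclised to 6 with NaOAc in refluxing EtOH.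

Step 3 is next. The iodane may attack the electron-rich chromene double bond, and dehydrogenation to the flavone or ring contraction can compete with the aryl shift. The fallback sets out from 7 and comes back at 8, and takes the double bond out of play. 7 is hydrogenated (H2, Pd/C, EtOAc, rt) to 7-methoxy-2-(5-methoxy-2,2-dimethylchroman-6-yl)chroman-4-one F4. The aryl shift is run on F4 under the step 3 conditions to give 7-methoxy-3-(5-methoxy-2,2-dimethylchroman-6-yl)-4H-chromen-4-one F5. Dehydrogenation of the chroman ring with DDQ in refluxing benzene restores the chromene and gives 8.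

Step 2 is third. Carbonate can open the flavanone through the ortho-phenoxide (retro-oxa-Michael) and then alkylate the wrong phenol of the open chalcone. The fallback sets out from 4 and comes back at 7, and methylates before ring C exists. Step 1 is stopped after its first stage and 4 is isolated. 4 is methylated (MeI, K2CO3, DMF, 60 °C) to 5-methoxy-2,2-dimethyl-2H-chromene-6-carbaldehyde F2. F2 and 3 give, under KOH in EtOH, (E)-1-(2-hydroxy-4-methoxyphenyl)-3-(5-methoxy-2,2-dimethyl-2H-chromen-6-yl)prop-2-en-1-one F3. F3 is cyclised to 7 with NaOAc in refluxing EtOH. Uncyclised F3 can be carried along, because the step 3 conditions move the same aryl group in the open chalcone.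

**Further compounds**
F1 | step 1 | 2-hydroxy-4-[(2-methylbut-3-yn-2-yl)oxy]benzaldehyde | O=Cc1ccc(OC(C)(C)C#C)cc1O
F2 | step 2 | 5-methoxy-2,2-dimethyl-2H-chromene-6-carbaldehyde | O=Cc1ccc2OC(C)(C)C=Cc2c1OC
F3 | step 2 | (E)-1-(2-hydroxy-4-methoxyphenyl)-3-(5-methoxy-2,2-dimethyl-2H-chromen-6-yl)prop-2-en-1-one | COc1ccc(C(=O)/C=C/c2ccc3OC(C)(C)C=Cc3c2OC)c(O)c1
F4 | step 3 | (±)-7-methoxy-2-(5-methoxy-2,2-dimethylchroman-6-yl)chroman-4-one, racemic at C2 | COc1ccc2C(=O)CC(c3ccc4OC(C)(C)CCc4c3OC)Oc2c1
F5 | step 3 | 7-methoxy-3-(5-methoxy-2,2-dimethylchroman-6-yl)-4H-chromen-4-one | COc1ccc2c(=O)c(-c3ccc4OC(C)(C)CCc4c3OC)coc2c1
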